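**Retrosynthetic overview**
1. Target ⇒ diol 27 by two late acylations: lipase acetylation at O13, then angeloylation at O8.
2. Butenolide ⇒ intramolecular Horner–Wadsworth–Emmons closure of C7=C11 on a C7 ketone, itself unmasked by ozonolysis of a 7-methylidene group.
3. Ten-membered carbocycle ⇒ Nozaki–Hiyama–Kishi closure of C6–C7 between an epoxy aldehyde and an alkenyl triflate.
4. Open chain ⇒ geraniol (C6–C5–C4–C3–C2–C1–C10–C9, plus C14, C15) and ethyl 1,3-dithiane-2-carboxylate (C8, C7); Sharpless epoxide at C4/C5, ketoreductase carbinol at C8, Shi epoxide at C1/C10.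
5. Ring order: the two oxiranes on the open chain, then the ten-membered carbocycle, then the butenolide.

Assumption: ring positions use germacrane numbering (C1–C10 in the ring, C11–C13 lactone carbons, C14 on C10, C15 on C4); TBS = tert-butyldimethylsilyl, PMB = 4-methoxybenzyl; an (S)-selective ketoreductase for 8 is taken from a commercial panel.

**Route**

Step 1
Reactants: 1 geraniol
Product: 2 [(2R,3R)-3-methyl-3-(4-methylpent-3-en-1-yl)oxiran-2-yl]methanol
Conditions: Ti(OiPr)4 (5 mol %), D-(−)-diethyl tartrate (6 mol %), tBuOOH, 4 Å MS, CH2Cl2, −20 °C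
Reagents that add atoms: tert-butyl hydroperoxide CC(C)(C)OO
Why: Sharpless asymmetric epoxidation touches only the allylic alkene, and the D-(−)-tartrate catalyst delivers oxygen to the face that gives the (2R,3R)-epoxide, which becomes C4 and C5 of the target.

Step 2
Reactants: 2 epoxy alcohol
Product: 3 tert-butyl(dimethyl){[(2R,3R)-3-methyl-3-(4-methylpent-3-en-1-yl)oxiran-2-yl]methoxy}silane
Conditions: TBSCl, imidazole, DMF, 0 °C → rt
Reagents that add atoms: tert-butyldimethylsilyl chloride CC(C)(C)[Si](C)(C)Cl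
Why: Routine silylation of the primary alcohol protects the future C6 oxygen through the base and organometallic steps.

Step 3
Reactants: 3 TBS ether
Product: 4 (2E)-2-methyl-5-[(2R,3R)-2-methyl-3-(TBS-oxymethyl)oxiran-2-yl]pent-2-en-1-ol
Conditions: SeO2 (0.3 equiv), tBuOOH (3 equiv), CH2Cl2, 0 °C → rt
Reagents that add atoms: selenium dioxide O=[Se]=O; tert-butyl hydroperoxide CC(C)(C)OO
Why: Sharpless–Umbreit allylic oxidation (ene reaction, then [2,3]-sigmatropic shift) hydroxylates the E methyl group of the only alkene and keeps the E geometry.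

Step 4
Reactants: 4 allylic alcohol
Product: 5 {[(2R,3R)-3-[(3E)-5-bromo-4-methylpent-3-en-1-yl]-3-methyloxiran-2-yl]methoxy}(tert-butyl)dimethylsilane
Conditions: CBr4, PPh3, 2,6-lutidine (0.2 equiv), CH2Cl2, −20 → 0 °C
Reagents that add atoms: carbon tetrabromide BrC(Br)(Br)Br
Why: The Appel reaction converts the primary allylic alcohol to the bromide under near-neutral conditions that spare the epoxide and silyl ether.

Step 5
Reactants: 5 allylic bromide; 6 ethyl 1,3-dithiane-2-carboxylate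
Product: 7 ethyl 2-{(2E)-2-methyl-5-[(2R,3R)-2-methyl-3-(TBS-oxymethyl)oxiran-2-yl]pent-2-en-1-yl}-1,3-dithiane-2-carboxylate
Conditions: NaH, DMF–toluene (1:1), 0 °C → rt
Reagents that add atoms: none
Why: SN2 alkylation of the soft, sulfur- and ester-stabilised carbanion at the primary allylic bromide forms C8–C9 without allylic transposition.

Step 6
Reactants: 7 dithiane ester
Product: 8 ethyl (4E)-4-methyl-7-[(2R,3R)-2-methyl-3-(TBS-oxymethyl)oxiran-2-yl]-2-oxohept-4-enoate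
Conditions: PhI(OCOCF3)2 (1.5 equiv), solid NaHCO3, MeCN–H2O (9:1), 0 °C, 15 min; crude product used at once
Reagents that add atoms: water O
Why: Oxidative dithiane hydrolysis with the hypervalent iodine reagent (Stork–Zhao) is fast and, when buffered, leaves the alkene, epoxide and silyl ether alone.

Step 7
Reactants: 8 2-oxo ester
Product: 9 ethyl (2S,4E)-2-hydroxy-4-methyl-7-[(2R,3R)-2-methyl-3-(TBS-oxymethyl)oxiran-2-yl]hept-4-enoate
Conditions: (S)-selective ketoreductase, NADP+ (cat.), iPrOH (10 vol %), phosphate buffer pH 7.0, DMSO (5 vol %), 30 °C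
Reagents that add atoms: none
Why: Enzymatic asymmetric ketone reduction: the ketoreductase delivers hydride from NADPH (recycled from propan-2-ol) to one face of the activated 2-oxo ester at neutral pH and sets C8 as S.

Step 8
Reactants: 9 hydroxy ester
Product: 10 ethyl (2S,4E)-4-methyl-7-[(2R,3R)-2-methyl-3-(TBS-oxymethyl)oxiran-2-yl]-2-(PMB-oxy)hept-4-enoate
Conditions: 4-methoxybenzyl bromide, Ag2O, 4 Å MS, CH2Cl2, rt, dark
Reagents that add atoms: 4-methoxybenzyl bromide COc1ccc(CBr)cc1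
Why: Silver-oxide-mediated Williamson etherification is neutral, so the α-stereocentre of the ester and the epoxide are not disturbed.

Step 9
Reactants: 10 PMB ether
Product: 11 ethyl (2S)-3-[(2R,3R)-2-methyl-3-{2-[(2R,3R)-2-methyl-3-(TBS-oxymethyl)oxiran-2-yl]ethyl}oxiran-2-yl]-2-(PMB-oxy)propanoate
Conditions: Shi ketone from D-fructose (0.3 equiv), KHSO5 (as 2KHSO5·KHSO4·K2SO4), K2CO3, Bu4NHSO4 (cat.), MeCN–CH2(OMe)2–aq. buffer pH 10.5, 0 °C
Reagents that add atoms: potassium peroxymonosulfate [K+].[O-]S(=O)(=O)OO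
Why: Shi asymmetric epoxidation: the chiral dioxirane attacks the only alkene through a spiro transition state under catalyst control and gives the (R,R)-epoxide that becomes C1 and C10.

Step 10
Reactants: 11 diepoxy ester
Product: 12 (2S)-N-methoxy-N-methyl-3-[(2R,3R)-2-methyl-3-{2-[(2R,3R)-2-methyl-3-(TBS-oxymethyl)oxiran-2-yl]ethyl}oxiran-2-yl]-2-(PMB-oxy)propanamide
Conditions: MeNH(OMe)·HCl, iPrMgCl, THF, −20 → 0 °C
Reagents that add atoms: N,O-dimethylhydroxylamine hydrochloride CNOC.Cl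
Why: Ester aminolysis by the chloromagnesium amide gives the Weinreb amide at low temperature, where trisubstituted epoxides and the α-alkoxy stereocentre are stable.

Step 11
Reactants: 12 Weinreb amide
Product: 13 (3S)-4-[(2R,3R)-2-methyl-3-{2-[(2R,3R)-2-methyl-3-(TBS-oxymethyl)oxiran-2-yl]ethyl}oxiran-2-yl]-3-(PMB-oxy)butan-2-one
Conditions: MeMgBr, THF, −10 °C; aq. NH4Cl
Reagents that add atoms: methylmagnesium bromide C[Mg]Br
Why: Weinreb ketone synthesis: the stable magnesium chelate stops the addition at the methyl ketone stage.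

Step 12
Reactants: 13 methyl ketone
Product: 15 (3S)-4-[(2R,3R)-2-methyl-3-{2-[(2R,3R)-2-methyl-3-(TBS-oxymethyl)oxiran-2-yl]ethyl}oxiran-2-yl]-3-(PMB-oxy)but-1-en-2-yl trifluoromethanesulfonate, via potassium enolate 14 (not isolated)
Conditions: KN(SiMe3)2, THF, −78 °C; then PhNTf2, −78 → −20 °C
Reagents that add atoms: N-phenylbis(trifluoromethanesulfonimide) FC(F)(F)S(=O)(=O)N(c1ccccc1)S(=O)(=O)C(F)(F)F
Why: Kinetic deprotonation by the bulky base occurs at the methyl group and not at the hindered C8–H, and O-triflation gives the 2-triflyloxy-1-alkene that will carry C7 as a nucleophile.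

Step 13
Reactants: 15 alkenyl triflate
Product: 16 (3S)-4-[(2R,3R)-3-{2-[(2R,3R)-3-(hydroxymethyl)-2-methyloxiran-2-yl]ethyl}-2-methyloxiran-2-yl]-3-(PMB-oxy)but-1-en-2-yl trifluoromethanesulfonate
Conditions: Bu4NF, AcOH (1:1), THF, 0 °C → rt
Reagents that add atoms: none
Why: Buffered fluoride desilylation frees the primary alcohol without eliminating the alkenyl triflate or opening the epoxides.

Step 14
Reactants: 16 epoxy alcohol
Product: 17 (3S)-4-[(2R,3R)-3-{2-[(2R,3S)-3-formyl-2-methyloxiran-2-yl]ethyl}-2-methyloxiran-2-yl]-3-(PMB-oxy)but-1-en-2-yl trifluoromethanesulfonate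
Conditions: Dess–Martin periodinane, NaHCO3, CH2Cl2, 0 °C → rt
Reagents that add atoms: none
Why: Buffered Dess–Martin oxidation gives the sensitive epoxy aldehyde without epimerisation (the 3S label on the formyl-bearing carbon is a priority change only).

Step 15
Reactants: 17 epoxy aldehyde
Product: 18 (1R,4R,5R,6S,8S,10R)-1,10:4,5-diepoxy-4,10-dimethyl-7-methylidene-8-(PMB-oxy)cyclodecan-6-ol
Conditions: CrCl2 (8 equiv), NiCl2 (0.1 equiv), degassed DMF, 2 mM, rt; aq. work-up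
Reagents that add atoms: none
Why: Intramolecular Nozaki–Hiyama–Kishi reaction: the alkenylchromium species formed under nickel catalysis adds only to the aldehyde at high dilution, anti to the epoxide C–O bond and with the chromium-bound oxygen turned away from the C4 methyl group, which is expected to give the 6S carbinol.

Step 16
Reactants: 19 4-methoxybenzyl alcohol; 20 ethyl 2-(diethoxyphosphoryl)prop-2-enoate
Product: 21 ethyl 2-(diethoxyphosphoryl)-3-(PMB-oxy)propanoate (racemic)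
Conditions: KOtBu (5 mol %), THF, 0 °C
Reagents that add atoms: none
Why: Base-catalysed oxa-Michael addition of the alcohol to the doubly activated vinylphosphonate installs the protected C13 oxygen.

Step 17
Reactants: 21 phosphonate ester
Product: 22 2-(diethoxyphosphoryl)-3-(PMB-oxy)propanoic acid (racemic)
Conditions: Me3SnOH, 1,2-dichloroethane, 70 °C; dilute aq. HCl wash
Reagents that add atoms: trimethyltin hydroxide C[Sn](C)(C)O
Why: Neutral ester hydrolysis with the tin hydroxide avoids the phosphonate carbanion and so avoids retro-Michael loss of the PMB-oxy group.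

Step 18
Reactants: 18 macrocyclic allylic alcohol; 22 phosphonate acid
Product: 23 (1R,4R,5R,6S,8S,10R)-1,10:4,5-diepoxy-4,10-dimethyl-7-methylidene-8-(PMB-oxy)cyclodecan-6-yl 2-(diethoxyphosphoryl)-3-(PMB-oxy)propanoate (both epimers at the phosphonate carbon)
Conditions: DCC, DMAP (cat.), CH2Cl2, 0 °C → rt
Reagents that add atoms: none
Why: Steglich esterification of the α-phosphono acid acylates the hindered C6 hydroxyl and places C11, C12 and C13 on O6.

Step 19
Reactants: 23 phosphonate ester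
Product: 25 (1R,4R,5R,6R,8S,10R)-1,10:4,5-diepoxy-4,10-dimethyl-7-oxo-8-(PMB-oxy)cyclodecan-6-yl 2-(diethoxyphosphoryl)-3-(PMB-oxy)propanoate, via ozonide 24 (not isolated)
Conditions: O3, CH2Cl2, −78 °C (Sudan Red 7B end point); then PPh3, −78 °C → rt
Reagents that add atoms: ozone [O-][O+]=O
Why: Ozonolysis cleaves the only C=C bond to the C7 ketone, the anisyl rings reacting much more slowly when the dye marks the end point (6R is a priority change, not an inversion).

Step 20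
Reactants: 25 keto phosphonate
Product: 26 (1R,4R,5R,6S,8S,10R)-1,10:4,5-diepoxy-8,13-bis(PMB-oxy)germacr-7(11)-en-12,6-olide
Conditions: LiCl, iPr2NEt, MeCN, 0 °C → rt
Reagents that add atoms: none
Why: Intramolecular Horner–Wadsworth–Emmons olefination under Masamune–Roush conditions: the lithium-chelated phosphonate anion attacks the adjacent C7 ketone and forms the tetrasubstituted C7=C11 butenolide faster than C6 enolisation or β-alkoxy loss.

Step 21
Reactants: 26 bis-PMB butenolide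
Product: 27 (1R,4R,5R,6S,8S,10R)-1,10:4,5-diepoxy-8,13-dihydroxygermacr-7(11)-en-12,6-olide
Conditions: DDQ (2.5 equiv), CH2Cl2–pH 7 phosphate buffer (10:1), 0 °C → rt
Reagents that add atoms: none
Why: Oxidative PMB cleavage by DDQ (benzylic hydride abstraction, then hydrolysis) removes both ethers under neutral conditions that spare the epoxides and the butenolide.

Step 22
Reactants: 27 diol
Product: 28 (1R,4R,5R,6S,8S,10R)-13-acetoxy-1,10:4,5-diepoxy-8-hydroxygermacr-7(11)-en-12,6-olide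
Conditions: lipase (Candida antarctica lipase B, immobilised), vinyl acetate, tBuOMe, 30 °C
Reagents that add atoms: vinyl acetate CC(=O)OC=C
Why: Lipase-catalysed transesterification acylates only the unhindered primary C13 hydroxyl, leaves the hindered secondary C8 hydroxyl free, and is irreversible because vinyl alcohol tautomerises.

Step 23
Reactants: 28 monoacetate; 29 angelic acid, (2Z)-2-methylbut-2-enoic acid
Product: 31 (1R,4R,5R,6S,8S,10R)-13-acetoxy-1,10:4,5-diepoxy-8-[(2Z)-2-methylbut-2-enoyloxy]germacr-7(11)-en-12,6-olide, via mixed anhydride 30 (not isolated)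
Conditions: 29, 2,4,6-trichlorobenzoyl chloride, Et3N, toluene, rt, amine salt filtered off; then 28, toluene, 75 °C
Reagents that add atoms: none
Why: Yamaguchi-type esterification through the mixed anhydride, run without a nucleophilic catalyst, acylates the C8 hydroxyl at the less hindered angeloyl carbonyl and keeps the Z geometry.

**Compound list**
1 | geraniol, (2E)-3,7-dimethylocta-2,6-dien-1-ol | CC(C)=CCC/C(C)=C/CO | starting material
2 | [(2R,3R)-3-methyl-3-(4-methylpent-3-en-1-yl)oxiran-2-yl]methanol | CC(C)=CCC[C@@]1(C)O[C@@H]1CO | intermediate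
3 | tert-butyl(dimethyl){[(2R,3R)-3-methyl-3-(4-methylpent-3-en-1-yl)oxiran-2-yl]methoxy}silane | CC(C)=CCC[C@@]1(C)O[C@@H]1CO[Si](C)(C)C(C)(C)C | intermediate
4 | (2E)-2-methyl-5-[(2R,3R)-2-methyl-3-(TBS-oxymethyl)oxiran-2-yl]pent-2-en-1-ol | OC/C(C)=C/CC[C@@]1(C)O[C@@H]1CO[Si](C)(C)C(C)(C)C | intermediate
5 | {[(2R,3R)-3-[(3E)-5-bromo-4-methylpent-3-en-1-yl]-3-methyloxiran-2-yl]methoxy}(tert-butyl)dimethylsilane | BrC/C(C)=C/CC[C@@]1(C)O[C@@H]1CO[Si](C)(C)C(C)(C)C | intermediate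
6 | ethyl 1,3-dithiane-2-carboxylate | CCOC(=O)C1SCCCS1 | starting material
7 | ethyl 2-{(2E)-2-methyl-5-[(2R,3R)-2-methyl-3-(TBS-oxymethyl)oxiran-2-yl]pent-2-en-1-yl}-1,3-dithiane-2-carboxylate | CCOC(=O)C1(C/C(C)=C/CC[C@@]2(C)O[C@@H]2CO[Si](C)(C)C(C)(C)C)SCCCS1 | intermediate
8 | ethyl (4E)-4-methyl-7-[(2R,3R)-2-methyl-3-(TBS-oxymethyl)oxiran-2-yl]-2-oxohept-4-enoate | CCOC(=O)C(=O)C/C(C)=C/CC[C@@]1(C)O[C@@H]1CO[Si](C)(C)C(C)(C)C | intermediate
9 | ethyl (2S,4E)-2-hydroxy-4-methyl-7-[(2R,3R)-2-methyl-3-(TBS-oxymethyl)oxiran-2-yl]hept-4-enoate | O[C@H](C(=O)OCC)C/C(C)=C/CC[C@@]1(C)O[C@@H]1CO[Si](C)(C)C(C)(C)C | intermediate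
10 | ethyl (2S,4E)-4-methyl-7-[(2R,3R)-2-methyl-3-(TBS-oxymethyl)oxiran-2-yl]-2-(PMB-oxy)hept-4-enoate | COc1ccc(CO[C@H](C(=O)OCC)C/C(C)=C/CC[C@@]2(C)O[C@@H]2CO[Si](C)(C)C(C)(C)C)cc1 | intermediate
11 | ethyl (2S)-3-[(2R,3R)-2-methyl-3-{2-[(2R,3R)-2-methyl-3-(TBS-oxymethyl)oxiran-2-yl]ethyl}oxiran-2-yl]-2-(PMB-oxy)propanoate | COc1ccc(CO[C@H](C(=O)OCC)C[C@@]2(C)O[C@@H]2CC[C@@]2(C)O[C@@H]2CO[Si](C)(C)C(C)(C)C)cc1 | intermediate
12 | (2S)-N-methoxy-N-methyl-3-[(2R,3R)-2-methyl-3-{2-[(2R,3R)-2-methyl-3-(TBS-oxymethyl)oxiran-2-yl]ethyl}oxiran-2-yl]-2-(PMB-oxy)propanamide | COc1ccc(CO[C@H](C(=O)N(C)OC)C[C@@]2(C)O[C@@H]2CC[C@@]2(C)O[C@@H]2CO[Si](C)(C)C(C)(C)C)cc1 | intermediate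
13 | (3S)-4-[(2R,3R)-2-methyl-3-{2-[(2R,3R)-2-methyl-3-(TBS-oxymethyl)oxiran-2-yl]ethyl}oxiran-2-yl]-3-(PMB-oxy)butan-2-one | COc1ccc(CO[C@H](C(C)=O)C[C@@]2(C)O[C@@H]2CC[C@@]2(C)O[C@@H]2CO[Si](C)(C)C(C)(C)C)cc1 | intermediate
14 | potassium (3S)-4-[(2R,3R)-2-methyl-3-{2-[(2R,3R)-2-methyl-3-(TBS-oxymethyl)oxiran-2-yl]ethyl}oxiran-2-yl]-3-(PMB-oxy)but-1-en-2-olate | COc1ccc(CO[C@H](C(=C)[O-])C[C@@]2(C)O[C@@H]2CC[C@@]2(C)O[C@@H]2CO[Si](C)(C)C(C)(C)C)cc1.[K+] | intermediate
15 | (3S)-4-[(2R,3R)-2-methyl-3-{2-[(2R,3R)-2-methyl-3-(TBS-oxymethyl)oxiran-2-yl]ethyl}oxiran-2-yl]-3-(PMB-oxy)but-1-en-2-yl trifluoromethanesulfonate | COc1ccc(CO[C@H](C(=C)OS(=O)(=O)C(F)(F)F)C[C@@]2(C)O[C@@H]2CC[C@@]2(C)O[C@@H]2CO[Si](C)(C)C(C)(C)C)cc1 | intermediate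
16 | (3S)-4-[(2R,3R)-3-{2-[(2R,3R)-3-(hydroxymethyl)-2-methyloxiran-2-yl]ethyl}-2-methyloxiran-2-yl]-3-(PMB-oxy)but-1-en-2-yl trifluoromethanesulfonate | COc1ccc(CO[C@H](C(=C)OS(=O)(=O)C(F)(F)F)C[C@@]2(C)O[C@@H]2CC[C@@]2(C)O[C@@H]2CO)cc1 | intermediate
17 | (3S)-4-[(2R,3R)-3-{2-[(2R,3S)-3-formyl-2-methyloxiran-2-yl]ethyl}-2-methyloxiran-2-yl]-3-(PMB-oxy)but-1-en-2-yl trifluoromethanesulfonate | COc1ccc(CO[C@H](C(=C)OS(=O)(=O)C(F)(F)F)C[C@@]2(C)O[C@@H]2CC[C@@]2(C)O[C@@H]2C=O)cc1 | intermediate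
18 | (1R,4R,5R,6S,8S,10R)-1,10:4,5-diepoxy-4,10-dimethyl-7-methylidene-8-(PMB-oxy)cyclodecan-6-ol | COc1ccc(CO[C@H]2C[C@@]3(C)O[C@@H]3CC[C@@]3(C)O[C@@H]3[C@@H](O)C2=C)cc1 | intermediate
19 | 4-methoxybenzyl alcohol | COc1ccc(CO)cc1 | starting material
20 | ethyl 2-(diethoxyphosphoryl)prop-2-enoate | CCOC(=O)C(=C)P(=O)(OCC)OCC | starting material
21 | ethyl 2-(diethoxyphosphoryl)-3-(PMB-oxy)propanoate, racemic | CCOC(=O)C(COCc1ccc(OC)cc1)P(=O)(OCC)OCC | intermediate
22 | 2-(diethoxyphosphoryl)-3-(PMB-oxy)propanoic acid, racemic | OC(=O)C(COCc1ccc(OC)cc1)P(=O)(OCC)OCC | intermediate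
23 | (1R,4R,5R,6S,8S,10R)-1,10:4,5-diepoxy-4,10-dimethyl-7-methylidene-8-(PMB-oxy)cyclodecan-6-yl 2-(diethoxyphosphoryl)-3-(PMB-oxy)propanoate | COc1ccc(CO[C@H]2C[C@@]3(C)O[C@@H]3CC[C@@]3(C)O[C@@H]3[C@@H](OC(=O)C(COCc3ccc(OC)cc3)P(=O)(OCC)OCC)C2=C)cc1 | intermediate
24 | ozonide of 23: 1,2,4-trioxolane spiro-fused at C7 | COc1ccc(CO[C@H]2C[C@@]3(C)O[C@@H]3CC[C@@]3(C)O[C@@H]3[C@@H](OC(=O)C(COCc3ccc(OC)cc3)P(=O)(OCC)OCC)C24OCOO4)cc1 | intermediate
25 | (1R,4R,5R,6R,8S,10R)-1,10:4,5-diepoxy-4,10-dimethyl-7-oxo-8-(PMB-oxy)cyclodecan-6-yl 2-(diethoxyphosphoryl)-3-(PMB-oxy)propanoate | COc1ccc(CO[C@H]2C[C@@]3(C)O[C@@H]3CC[C@@]3(C)O[C@@H]3[C@@H](OC(=O)C(COCc3ccc(OC)cc3)P(=O)(OCC)OCC)C2=O)cc1 | intermediate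
26 | (1R,4R,5R,6S,8S,10R)-1,10:4,5-diepoxy-8,13-bis(PMB-oxy)germacr-7(11)-en-12,6-olide | COc1ccc(CO[C@H]2C[C@@]3(C)O[C@@H]3CC[C@@]3(C)O[C@@H]3[C@H]3OC(=O)C(COCc4ccc(OC)cc4)=C23)cc1 | intermediate
27 | (1R,4R,5R,6S,8S,10R)-1,10:4,5-diepoxy-8,13-dihydroxygermacr-7(11)-en-12,6-olide | O[C@H]1C[C@@]2(C)O[C@@H]2CC[C@@]2(C)O[C@@H]2[C@H]2OC(=O)C(CO)=C12 | intermediate
28 | (1R,4R,5R,6S,8S,10R)-13-acetoxy-1,10:4,5-diepoxy-8-hydroxygermacr-7(11)-en-12,6-olide | O[C@H]1C[C@@]2(C)O[C@@H]2CC[C@@]2(C)O[C@@H]2[C@H]2OC(=O)C(COC(C)=O)=C12 | intermediate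
29 | angelic acid, (2Z)-2-methylbut-2-enoic acid | C/C=C(/C)C(=O)O | starting material
30 | (2Z)-2-methylbut-2-enoic 2,4,6-trichlorobenzoic anhydride | C/C=C(/C)C(=O)OC(=O)c1c(Cl)cc(Cl)cc1Cl | intermediate
31 | (1R,4R,5R,6S,8S,10R)-13-acetoxy-1,10:4,5-diepoxy-8-[(2Z)-2-methylbut-2-enoyloxy]germacr-7(11)-en-12,6-olide (CNP0251711.2) | C/C=C(/C)C(=O)O[C@H]1C[C@@]2(C)O[C@@H]2CC[C@@]2(C)O[C@@H]2[C@H]2OC(=O)C(COC(C)=O)=C12 | target

**Step count and risks**

Total steps: 23. Longest linear sequence: 21 (steps 1–15, then 18–23); steps 16–17 make acid 22.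

Most likely to fail:

Step 15 (ring closure). The ten-membered ring is strained, and the C6 configuration rests on a transition-state argument; an open-chain Felkin–Anh addition would favour the other epimer.

Step 20 (butenolide closure). The α-acyloxy ketone can enolise at C6 and open the neighbouring epoxide, and the phosphonate anion can lose the PMB-oxy group. The fallback sets out from 18 and comes back at 26, and uses neither a ketone nor a carbanion. Alcohol 18 is esterified (DCC, DMAP) with 2-{[(4-methoxybenzyl)oxy]methyl}prop-2-enoic acid F1, made from 19 and 2-(bromomethyl)acrylic acid with NaH, to give the diene ester F2. Ring-closing metathesis with the second-generation Hoveyda–Grubbs catalyst in toluene at 80 °C then joins C7 and C11 directly to 26 with loss of ethene; this closure to a hindered tetrasubstituted alkene is itself demanding.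

Step 23 (angeloylation). The hindered C8 hydroxyl reacts slowly and angelates isomerise easily to tiglates. The fallback sets out from 28 and comes back at 31, and builds the Z double bond on the molecule. Alcohol 28 is esterified (DCC, DMAP) with 2-[bis(2,2,2-trifluoroethoxy)phosphoryl]propanoic acid F3, obtained by hydrolysis of its commercial ethyl ester, to give the phosphonate ester F4. Still–Gennari olefination of F4 with acetaldehyde (KN(SiMe3)2, 18-crown-6, THF, −78 °C) gives the Z-configured 2-methylbut-2-enoate 31.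

**Further compounds**
F1 | step 20 | 2-{[(4-methoxybenzyl)oxy]methyl}prop-2-enoic acid | C=C(COCc1ccc(OC)cc1)C(=O)O
F2 | step 20 | (1R,4R,5R,6S,8S,10R)-1,10:4,5-diepoxy-4,10-dimethyl-7-methylidene-8-(PMB-oxy)cyclodecan-6-yl 2-{[(4-methoxybenzyl)oxy]methyl}prop-2-enoate | COc1ccc(CO[C@H]2C[C@@]3(C)O[C@@H]3CC[C@@]3(C)O[C@@H]3[C@@H](OC(=O)C(=C)COCc3ccc(OC)cc3)C2=C)cc1
F3 | step 23 | 2-[bis(2,2,2-trifluoroethoxy)phosphoryl]propanoic acid | CC(C(=O)O)P(=O)(OCC(F)(F)F)OCC(F)(F)F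
F4 | step 23 | (1R,4R,5R,6S,8S,10R)-13-acetoxy-1,10:4,5-diepoxy-12-oxo-12,6-olidogermacr-7(11)-en-8-yl 2-[bis(2,2,2-trifluoroethoxy)phosphoryl]propanoate | CC(C(=O)O[C@H]1C[C@@]2(C)O[C@@H]2CC[C@@]2(C)O[C@@H]2[C@H]2OC(=O)C(COC(C)=O)=C12)P(=O)(OCC(F)(F)F)OCC(F)(F)F
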